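Late in elm, solid substrate reads 0%, and target reads 14.5% at 4.00 d and 14.9% at 5.00 d; with a scatter of 0.5 percentage points on each reading, these two can't show whether target has stopped rising.

| flask | solid substrate | protic impurity | remark | time |
|---|---|---|---|---|
| elm | 0.16 M | 0.040 M | run made earlier |  |
| ash | 0.68 M | 0.040 M | run made earlier |  |
| oak | 1.6 M | 0.040 M | run made earlier |  |
| amber | 0.20 M | 0.0400 M |  | 10 d |
| blue | 0.60 M | 0.0400 M |  | 10 d |
| grey | 2.0 M | 0.0400 M |  | 10 d |

| run | time / d | target / % | solid substrate / % |
|---|---|---|---|
| elm | 1.25 | 1.9 | 12.6 |
| elm | 2.50 | 8.0 | 0 |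
| elm | 4.00 | 14.5 | 0 |
| elm | 5.00 | 14.9 | 0 |
| ash | 0.417 | 0 | 91.6 |
| ash | 0.833 | 0.3 | 85.2 |
| ash | 2.00 | 1.9 | 67.8 |
| ash | 5.00 | 7.4 | 25.7 |
| oak | 1.25 | 0.4 | 91.5 |
| oak | 2.50 | 0.8 | 83.1 |
| oak | 4.00 | 2.4 | 74.3 |
| oak | 5.00 | 3.6 | 68.3 |

(scatter of a reading: 0.5 percentage points)

- solid substrate is a solid; its amount is given per volume of the solution
- at the start none of the solid substrate is in solution
- "hardly changes" means that all values lie within two and a half points (for a concentration: within two and a half percent of the largest)

* [target] at the end for amber, blue, grey, in this order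
* the shape of the row from first to last (rises all the way / falls, then rises / falls all the way / rises, then falls / hardly changes)

I follow one molecule of solid. Once dissolved, it meets a fork: the protic impurity may catch it. I assume one for one, so in elm the impurity can claim 25.0% of the charge. Elm then gives 19.9% for the target share, a selectivity: target at the last reading divided by the fraction of the charge that escaped the impurity. I assume this share holds in each flask.

The first setting is the charge. A larger charge shrinks the impurity's claim to 20.0% in amber, 6.67% in blue and 2.00% in grey. With dissolving complete, target would reach 15.9% of the charge in amber and 18.5% in blue.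

The second setting is the time. Oak's readings give a dissolving pace of 0.101 M d⁻¹, and its target trails the dissolving by 1.75 d. Blue needs 7.66 d with that trail, less than the time allowed. Grey's solid alone needs 19.7 d, more than the time allowed. So I reckon grey at 7.92% of its charge. In molar terms my row is 0.0318 M, 0.111 M, 0.158 M, and it rises.

The forecast gives 0.032 M, 0.11 M, 0.15 M, shape rises all the way, a little below me on grey, with grey expected to “still hold about half its solid”.

The flask gives 0.0341 M, 0.110 M, 0.148 M; the shape is rises all the way.

    intermediate B ⇌ intermediate C (K = 47.3, k = 0.00184 min⁻¹)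
    intermediate C → target (k = 3.93 × 10⁻⁴ min⁻¹)
    intermediate A → intermediate B (k = 0.00111 min⁻¹)
    starting material → intermediate A (k = 0.00200 min⁻¹)
    solid substrate ⇌ starting material, rate k5*(cs5 - [starting material]) while solid is left; crystals form when [starting material] > cs5 (solubility = 0.0770 M, k = 0.00149 min⁻¹)
    target ⇌ isomer of the product (K = 3.90, k = 0.00241 min⁻¹)
    starting material + protic impurity → quenched substrate (k = 0.0189 L mol⁻¹ min⁻¹)

At 10.0 d grey still holds 51.1% of its charge as solid substrate. At 100 d its solid stands at 0% and its quenched substrate at 2.00%. The target share on the remainder gives 19.5%, and grey's target stands at 20.0%.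

The runs were computed for an exercise; scatter was added.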